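**Strategy.** The route rests on disconnecting the bond between the formyl-bearing methine (chain C2 of the undecadienal, the exocyclic carbon on ring C3 of the cyclopentene) and the neighbouring chain methylene C3. That methine is an epimerisable α-formyl stereocentre, so it is built as a boron-bearing carbon. A sparteine-directed lithiation–borylation unites a cyclopentenylmethyl triisopropylbenzoate (enal masked as a dioxolane; made by Evans Diels–Alder, ozonolysis and aldol ring contraction) with homogeranyl pinacolboronate. In one operation the 1,2-metallate shift forms the C–C bond and fixes the (S) configuration under reagent control. A stereoretentive Matteson homologation then turns the temporary C–B bond into the formyl group.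

Key step: step 9

Remark: 17 and 18 are drawn without the coordinated (−)-sparteine; deprotonation by sBuLi/(−)-sparteine is assumed to be reagent-controlled (pro-S hydrogen), as is usual for O-alkyl 2,4,6-triisopropylbenzoates.

**Step 1**
Reactants: 1 tert-butyl(dimethyl)(prop-2-yn-1-yloxy)silane; 2 ethene
Product: 3 tert-butyl(dimethyl)[(2-methylidenebut-3-en-1-yl)oxy]silane
Conditions: Grubbs II (5 mol %), ethene (1 atm), toluene, 80 °C
Reagents that add atoms: none
Why: Ethene–alkyne cross-enyne metathesis converts a terminal alkyne with a propargylic oxygen into the 2-substituted buta-1,3-diene with full atom economy.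

**Step 2**
Reactants: 4 (4R)-4-benzyl-1,3-oxazolidin-2-one; 5 prop-2-enoyl chloride
Product: 6 (4R)-4-benzyl-3-(prop-2-enoyl)-1,3-oxazolidin-2-one
Conditions: MeMgBr, THF, 0 °C; then 5, −78 → 0 °C
Reagents that add atoms: none
Why: N-acylation of the magnesium salt of the oxazolidinone with the acid chloride is the standard entry to Evans acrylimides and limits anionic polymerisation.

**Step 3**
Reactants: 3 tert-butyl(dimethyl)[(2-methylidenebut-3-en-1-yl)oxy]silane; 6 (4R)-4-benzyl-3-(prop-2-enoyl)-1,3-oxazolidin-2-one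
Product: 7 (4R)-4-benzyl-3-{[(1S)-4-({[tert-butyl(dimethyl)silyl]oxy}methyl)cyclohex-3-en-1-yl]carbonyl}-1,3-oxazolidin-2-one
Conditions: Et2AlCl (1.4 equiv), CH2Cl2, −78 °C
Reagents that add atoms: none
Why: Evans auxiliary-controlled Diels–Alder reaction in which the chelated s-cis acrylimide–aluminium complex is attacked on the face opposite the benzyl group, which should set (S) at the ring carbon, while the larger HOMO coefficient at C1 of the 2-substituted diene should give the 1,4 ("para") adduct.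

**Step 4**
Reactants: 7 (4R)-4-benzyl-3-{[(1S)-4-({[tert-butyl(dimethyl)silyl]oxy}methyl)cyclohex-3-en-1-yl]carbonyl}-1,3-oxazolidin-2-one
Product: 8 [(1S)-4-({[tert-butyl(dimethyl)silyl]oxy}methyl)cyclohex-3-en-1-yl]methanol
Conditions: LiBH4, H2O (1 equiv), Et2O, 0 °C
Reagents that add atoms: none
Why: Reductive cleavage of the N-acyl oxazolidinone with lithium borohydride should give the primary alcohol without touching the stereocentre or the silyl ether and return the auxiliary.

**Step 5**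
Reactants: 8 [(1S)-4-({[tert-butyl(dimethyl)silyl]oxy}methyl)cyclohex-3-en-1-yl]methanol
Product: 9 [(1S)-4-({[tert-butyl(dimethyl)silyl]oxy}methyl)cyclohex-3-en-1-yl]methyl 2,4,6-tri(propan-2-yl)benzoate
Conditions: 2,4,6-triisopropylbenzoyl chloride, Et3N, DMAP (cat.), CH2Cl2, 40 °C
Reagents that add atoms: 2,4,6-tri(propan-2-yl)benzoyl chloride, CC(C)c1cc(C(C)C)c(C(=O)Cl)c(C(C)C)c1
Why: Esterification of the primary alcohol with the hindered aroyl chloride installs the triisopropylbenzoate that later serves as directing and leaving group in the lithiation–borylation.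

**Step 6**
Reactants: 9 [(1S)-4-({[tert-butyl(dimethyl)silyl]oxy}methyl)cyclohex-3-en-1-yl]methyl 2,4,6-tri(propan-2-yl)benzoate
Product: 12 [(1S)-3-({[tert-butyl(dimethyl)silyl]oxy}methyl)-2-formylcyclopent-2-en-1-yl]methyl 2,4,6-tri(propan-2-yl)benzoate, via secondary ozonide 10 (not isolated), via keto aldehyde 11 (not isolated)
Conditions: O3, CH2Cl2, −78 °C; Me2S, −78 °C → rt; solvent exchange; piperidine (0.2 equiv), AcOH (0.2 equiv), toluene, rt → 50 °C
Reagents that add atoms: ozone, [O-][O+]=O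
Why: Ozonolysis of the only alkene gives the 6-oxo aldehyde, and amine-catalysed intramolecular aldol condensation (enamine of the aldehyde onto the activated α-silyloxy ketone, 5-enolexo) should contract the ring to the cyclopentenecarbaldehyde, the stereocentre being β to the aldehyde and therefore untouched.

**Step 7**
Reactants: 12 [(1S)-3-({[tert-butyl(dimethyl)silyl]oxy}methyl)-2-formylcyclopent-2-en-1-yl]methyl 2,4,6-tri(propan-2-yl)benzoate
Product: 13 [(1S)-3-({[tert-butyl(dimethyl)silyl]oxy}methyl)-2-(1,3-dioxolan-2-yl)cyclopent-2-en-1-yl]methyl 2,4,6-tri(propan-2-yl)benzoate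
Conditions: (TMSOCH2)2, TMSOTf (cat.), CH2Cl2, −78 → −20 °C
Reagents that add atoms: 1,2-bis(trimethylsilyloxy)ethane, C[Si](C)(C)OCCO[Si](C)(C)C
Why: Noyori acetalisation should protect the enal as its dioxolane under aprotic conditions that neither shift the tetrasubstituted double bond nor cleave the silyl ether.

**Step 8**
Reactants: 14 (2E)-1-bromo-3,7-dimethylocta-2,6-diene (geranyl bromide); 15 2,2'-methylenebis(4,4,5,5-tetramethyl-1,3,2-dioxaborolane)
Product: 16 2-[(3E)-4,8-dimethylnona-3,7-dien-1-yl]-4,4,5,5-tetramethyl-1,3,2-dioxaborolane (homogeranyl pinacolboronate)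
Conditions: NaOtBu, THF, rt
Reagents that add atoms: none
Why: Alkoxide-induced deborylative alkylation, in which tert-butoxide turns the geminal bis(boronate) into an α-boryl carbanion that should displace the primary allylic bromide in SN2 fashion with the E geometry preserved.

**Step 9**
Reactants: 13 [(1S)-3-({[tert-butyl(dimethyl)silyl]oxy}methyl)-2-(1,3-dioxolan-2-yl)cyclopent-2-en-1-yl]methyl 2,4,6-tri(propan-2-yl)benzoate; 16 2-[(3E)-4,8-dimethylnona-3,7-dien-1-yl]-4,4,5,5-tetramethyl-1,3,2-dioxaborolane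
Product: 19 2-[(1S,4E)-1-[(1R)-3-({[tert-butyl(dimethyl)silyl]oxy}methyl)-2-(1,3-dioxolan-2-yl)cyclopent-2-en-1-yl]-5,9-dimethyldeca-4,8-dien-1-yl]-4,4,5,5-tetramethyl-1,3,2-dioxaborolane, via lithiated benzoate 17 (not isolated), via lithium boronate complex 18 (not isolated)
Conditions: sBuLi (1.3 equiv), (−)-sparteine (1.3 equiv), Et2O, −78 °C, 5 h; 16, −78 °C, 1 h; then rt → 35 °C
Reagents that add atoms: none
Why: Hoppe–Aggarwal lithiation–borylation: sBuLi/(−)-sparteine, directed by the benzoate carbonyl, should remove the pro-S hydrogen of the O–CH2 group to give the configurationally stable (S)-α-lithio benzoate 17, which the boronic ester 16 traps with retention as the boronate complex 18. On warming, the homogeranyl CH2 migrates from boron to carbon anti-periplanar to the departing triisopropylbenzoate (1,2-metallate rearrangement, inversion at carbon), forming the C–C bond and the (S)-configured secondary boronic ester. No ring is closed. The new stereocentre is set by the chiral diamine (reagent control) through this retention–inversion sequence, the ring stereocentre acting as a spectator. The step needs selection of one of the two O–CH2 hydrogens and deprotonation there in preference to the allylic and acetal C–H bonds, which the complex-induced proximity effect of the benzoate carbonyl at −78 °C should secure; the hindered aryl ester resists carbonyl attack and leaves without added Lewis acid.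

**Step 10**
Reactants: 19 2-[(1S,4E)-1-[(1R)-3-({[tert-butyl(dimethyl)silyl]oxy}methyl)-2-(1,3-dioxolan-2-yl)cyclopent-2-en-1-yl]-5,9-dimethyldeca-4,8-dien-1-yl]-4,4,5,5-tetramethyl-1,3,2-dioxaborolane
Product: 21 (2S,5E)-2-[(1R)-3-({[tert-butyl(dimethyl)silyl]oxy}methyl)-2-(1,3-dioxolan-2-yl)cyclopent-2-en-1-yl]-6,10-dimethylundeca-5,9-dienal, via α-chloro boronic ester 20 (not isolated)
Conditions: CH2Cl2, nBuLi, THF, −100 °C; 19, −100 °C → rt; then H2O2, pH 8 phosphate buffer, THF, 0 °C
Reagents that add atoms: dichloromethane (as LiCHCl2), ClCCl; hydrogen peroxide, OO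
Why: Matteson homologation, in which dichloromethyllithium adds to boron and the secondary alkyl group migrates with retention to give the α-chloro boronic ester, whose buffered oxidation unmasks the aldehyde, so the (S) centre from step 9 should be carried over unchanged.

**Step 11**
Reactants: 21 (2S,5E)-2-[(1R)-3-({[tert-butyl(dimethyl)silyl]oxy}methyl)-2-(1,3-dioxolan-2-yl)cyclopent-2-en-1-yl]-6,10-dimethylundeca-5,9-dienal
Product: 22 (2S,5E)-2-[(1R)-2-(1,3-dioxolan-2-yl)-3-(hydroxymethyl)cyclopent-2-en-1-yl]-6,10-dimethylundeca-5,9-dienal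
Conditions: TBAF, AcOH (1:1), THF, 0 °C → rt
Reagents that add atoms: none
Why: Fluoride-mediated cleavage of the primary silyl ether, buffered with acetic acid so that the α-stereocentre of the aldehyde should not epimerise and the dioxolane stays intact.

**Step 12**
Reactants: 22 (2S,5E)-2-[(1R)-2-(1,3-dioxolan-2-yl)-3-(hydroxymethyl)cyclopent-2-en-1-yl]-6,10-dimethylundeca-5,9-dienal
Product: 23 {(3R)-3-[(2S,5E)-6,10-dimethyl-1-oxoundeca-5,9-dien-2-yl]-2-(1,3-dioxolan-2-yl)cyclopent-1-en-1-yl}methyl acetate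
Conditions: Ac2O, pyridine, CH2Cl2, 0 °C → rt
Reagents that add atoms: acetic anhydride, CC(=O)OC(C)=O
Why: Acetylation of the primary allylic alcohol under mild basic conditions should leave the acetal and the α-branched aldehyde unchanged.

**Step 13**
Reactants: 23 {(3R)-3-[(2S,5E)-6,10-dimethyl-1-oxoundeca-5,9-dien-2-yl]-2-(1,3-dioxolan-2-yl)cyclopent-1-en-1-yl}methyl acetate
Product: 24 {(3R)-3-[(2S,5E)-6,10-dimethyl-1-oxoundeca-5,9-dien-2-yl]-2-formylcyclopent-1-en-1-yl}methyl acetate (CNP0280859.1)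
Conditions: PPTS (cat.), acetone/H2O (10:1), rt
Reagents that add atoms: water, O
Why: Mild acid hydrolysis of the allylic dioxolane (via a stabilised oxocarbenium ion) should free the conjugated aldehyde without cleaving the allylic acetate or enolising the α-branched aldehyde.

**Compound list**

1 | tert-butyl(dimethyl)(prop-2-yn-1-yloxy)silane | C#CCO[Si](C)(C)C(C)(C)C | starting material
2 | ethene | C=C | starting material
3 | tert-butyl(dimethyl)[(2-methylidenebut-3-en-1-yl)oxy]silane | C=CC(=C)CO[Si](C)(C)C(C)(C)C | intermediate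
4 | (4R)-4-benzyl-1,3-oxazolidin-2-one | O=C1N[C@H](Cc2ccccc2)CO1 | starting material
5 | prop-2-enoyl chloride | C=CC(=O)Cl | starting material
6 | (4R)-4-benzyl-3-(prop-2-enoyl)-1,3-oxazolidin-2-one | C=CC(=O)N1[C@H](Cc2ccccc2)COC1=O | intermediate
7 | (4R)-4-benzyl-3-{[(1S)-4-({[tert-butyl(dimethyl)silyl]oxy}methyl)cyclohex-3-en-1-yl]carbonyl}-1,3-oxazolidin-2-one | CC(C)(C)[Si](C)(C)OCC1=CC[C@@H](C(=O)N2[C@H](Cc3ccccc3)COC2=O)CC1 | intermediate
8 | [(1S)-4-({[tert-butyl(dimethyl)silyl]oxy}methyl)cyclohex-3-en-1-yl]methanol | CC(C)(C)[Si](C)(C)OCC1=CC[C@@H](CO)CC1 | intermediate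
9 | [(1S)-4-({[tert-butyl(dimethyl)silyl]oxy}methyl)cyclohex-3-en-1-yl]methyl 2,4,6-tri(propan-2-yl)benzoate | CC(C)(C)[Si](C)(C)OCC1=CC[C@@H](COC(=O)c2c(C(C)C)cc(C(C)C)cc2C(C)C)CC1 | intermediate
10 | secondary ozonide of 9 (1,2,4-trioxolane bridging the two former alkene carbons) | CC(C)(C)[Si](C)(C)OCC12CC[C@H](COC(=O)c3c(C(C)C)cc(C(C)C)cc3C(C)C)CC(O1)OO2 | intermediate
11 | (2S)-6-{[tert-butyl(dimethyl)silyl]oxy}-5-oxo-2-(2-oxoethyl)hexyl 2,4,6-tri(propan-2-yl)benzoate | O=CC[C@@H](COC(=O)c1c(C(C)C)cc(C(C)C)cc1C(C)C)CCC(=O)CO[Si](C)(C)C(C)(C)C | intermediate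
12 | [(1S)-3-({[tert-butyl(dimethyl)silyl]oxy}methyl)-2-formylcyclopent-2-en-1-yl]methyl 2,4,6-tri(propan-2-yl)benzoate | CC(C)(C)[Si](C)(C)OCC1=C(C=O)[C@@H](COC(=O)c2c(C(C)C)cc(C(C)C)cc2C(C)C)CC1 | intermediate
13 | [(1S)-3-({[tert-butyl(dimethyl)silyl]oxy}methyl)-2-(1,3-dioxolan-2-yl)cyclopent-2-en-1-yl]methyl 2,4,6-tri(propan-2-yl)benzoate | CC(C)(C)[Si](C)(C)OCC1=C(C2OCCO2)[C@@H](COC(=O)c3c(C(C)C)cc(C(C)C)cc3C(C)C)CC1 | intermediate
14 | (2E)-1-bromo-3,7-dimethylocta-2,6-diene (geranyl bromide) | CC(C)=CCC/C(C)=C/CBr | starting material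
15 | 2,2'-methylenebis(4,4,5,5-tetramethyl-1,3,2-dioxaborolane) | CC1(C)OB(CB2OC(C)(C)C(C)(C)O2)OC1(C)C | starting material
16 | 2-[(3E)-4,8-dimethylnona-3,7-dien-1-yl]-4,4,5,5-tetramethyl-1,3,2-dioxaborolane | CC(C)=CCC/C(C)=C/CCB1OC(C)(C)C(C)(C)O1 | intermediate
17 | (S)-lithio[(1S)-3-({[tert-butyl(dimethyl)silyl]oxy}methyl)-2-(1,3-dioxolan-2-yl)cyclopent-2-en-1-yl]methyl 2,4,6-tri(propan-2-yl)benzoate | CC(C)(C)[Si](C)(C)OCC1=C(C2OCCO2)[C@@H]([C@H]([Li])OC(=O)c3c(C(C)C)cc(C(C)C)cc3C(C)C)CC1 | intermediate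
18 | lithium boronate complex of 17 and 16 (boron bonded to pinacolate, the homogeranyl CH2 and the (S)-aroyloxy methine carbon) | CC(C)(C)[Si](C)(C)OCC1=C(C2OCCO2)[C@@H]([C@H]([B-]3(CC/C=C(\C)CCC=C(C)C)OC(C)(C)C(C)(C)O3)OC(=O)c4c(C(C)C)cc(C(C)C)cc4C(C)C)CC1.[Li+] | intermediate
19 | 2-[(1S,4E)-1-[(1R)-3-({[tert-butyl(dimethyl)silyl]oxy}methyl)-2-(1,3-dioxolan-2-yl)cyclopent-2-en-1-yl]-5,9-dimethyldeca-4,8-dien-1-yl]-4,4,5,5-tetramethyl-1,3,2-dioxaborolane | CC(C)(C)[Si](C)(C)OCC1=C(C2OCCO2)[C@@H]([C@@H](B3OC(C)(C)C(C)(C)O3)CC/C=C(\C)CCC=C(C)C)CC1 | intermediate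
20 | 2-[(2S,5E)-1-chloro-2-[(1R)-3-({[tert-butyl(dimethyl)silyl]oxy}methyl)-2-(1,3-dioxolan-2-yl)cyclopent-2-en-1-yl]-6,10-dimethylundeca-5,9-dien-1-yl]-4,4,5,5-tetramethyl-1,3,2-dioxaborolane (mixture at the CHCl carbon) | CC(C)(C)[Si](C)(C)OCC1=C(C2OCCO2)[C@@H]([C@@H](C(Cl)B3OC(C)(C)C(C)(C)O3)CC/C=C(\C)CCC=C(C)C)CC1 | intermediate
21 | (2S,5E)-2-[(1R)-3-({[tert-butyl(dimethyl)silyl]oxy}methyl)-2-(1,3-dioxolan-2-yl)cyclopent-2-en-1-yl]-6,10-dimethylundeca-5,9-dienal | CC(C)(C)[Si](C)(C)OCC1=C(C2OCCO2)[C@@H]([C@@H](C=O)CC/C=C(\C)CCC=C(C)C)CC1 | intermediate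
22 | (2S,5E)-2-[(1R)-2-(1,3-dioxolan-2-yl)-3-(hydroxymethyl)cyclopent-2-en-1-yl]-6,10-dimethylundeca-5,9-dienal | OCC1=C(C2OCCO2)[C@@H]([C@@H](C=O)CC/C=C(\C)CCC=C(C)C)CC1 | intermediate
23 | {(3R)-3-[(2S,5E)-6,10-dimethyl-1-oxoundeca-5,9-dien-2-yl]-2-(1,3-dioxolan-2-yl)cyclopent-1-en-1-yl}methyl acetate | CC(=O)OCC1=C(C2OCCO2)[C@@H]([C@@H](C=O)CC/C=C(\C)CCC=C(C)C)CC1 | intermediate
24 | {(3R)-3-[(2S,5E)-6,10-dimethyl-1-oxoundeca-5,9-dien-2-yl]-2-formylcyclopent-1-en-1-yl}methyl acetate | CC(=O)OCC1=C(C=O)[C@@H]([C@@H](C=O)CC/C=C(\C)CCC=C(C)C)CC1 | target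

**Totals.** 13 steps in all; the longest linear sequence is 11 steps (steps 1, 3–7 and 9–13).

**Steps most likely to fail**

Step 9. The chiral diamine and the adjacent ring stereocentre may be a mismatched pair, so that deprotonation becomes slow or loses its selectivity between the two O–CH2 hydrogens. The fallback sets out from 13: lithiation with sBuLi/TMEDA and quenching with Me3SnCl gives both α-stannyl benzoates, from which the (S)-configured [(trimethylstannyl)methyl] benzoate F1 is separated by chromatography. Tin–lithium exchange of F1 with nBuLi at −78 °C proceeds with retention and regenerates 17 as a single stereoisomer, so stereocontrol comes from separation and a stereospecific transmetalation instead of a kinetic deprotonation. Borylation with 16 and rearrangement then return to the route at 19.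

Step 10. Ate-complex formation at the hindered secondary boronic ester may be sluggish, or the aldehyde may partly epimerise during the oxidative work-up. The fallback sets out from 19 and uses the smaller, more reactive chloromethyllithium (BrCH2Cl, nBuLi, −78 °C) to give the homologated primary boronic ester F2. Oxidation with NaBO3 gives the primary alcohol F3, and Dess–Martin oxidation buffered with NaHCO3 comes back to the route at 21.

Step 3. The silyloxymethyl group polarises the diene only weakly, so the para/meta regioselectivity of the cycloaddition may erode and give inseparable regioisomers. The fallback sets out from 6 and uses the strongly para-directing 2-(trimethylsilyloxy)buta-1,3-diene under the same Lewis-acid conditions to give the silyl enol ether cycloadduct F4. CsF/PhNTf2 converts F4 regiospecifically into the enol triflate F5, Stille coupling with (tributylstannyl)methanol (Pd(PPh3)4, LiCl, dioxane) gives the allylic alcohol F6, and silylation with TBSCl/imidazole comes back to the route at 7.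

**Further compounds**

F1 | step 9 | (S)-[(1S)-3-({[tert-butyl(dimethyl)silyl]oxy}methyl)-2-(1,3-dioxolan-2-yl)cyclopent-2-en-1-yl](trimethylstannyl)methyl 2,4,6-tri(propan-2-yl)benzoate | CC(C)(C)[Si](C)(C)OCC1=C(C2OCCO2)[C@@H]([C@H]([Sn](C)(C)C)OC(=O)c3c(C(C)C)cc(C(C)C)cc3C(C)C)CC1
F2 | step 10 | 2-[(2S,5E)-2-[(1R)-3-({[tert-butyl(dimethyl)silyl]oxy}methyl)-2-(1,3-dioxolan-2-yl)cyclopent-2-en-1-yl]-6,10-dimethylundeca-5,9-dien-1-yl]-4,4,5,5-tetramethyl-1,3,2-dioxaborolane | CC(C)(C)[Si](C)(C)OCC1=C(C2OCCO2)[C@@H]([C@@H](CB3OC(C)(C)C(C)(C)O3)CC/C=C(\C)CCC=C(C)C)CC1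
F3 | step 10 | (2S,5E)-2-[(1R)-3-({[tert-butyl(dimethyl)silyl]oxy}methyl)-2-(1,3-dioxolan-2-yl)cyclopent-2-en-1-yl]-6,10-dimethylundeca-5,9-dien-1-ol | CC(C)(C)[Si](C)(C)OCC1=C(C2OCCO2)[C@@H]([C@@H](CO)CC/C=C(\C)CCC=C(C)C)CC1
F4 | step 3 | (4R)-4-benzyl-3-{[(1S)-4-[(trimethylsilyl)oxy]cyclohex-3-en-1-yl]carbonyl}-1,3-oxazolidin-2-one | C[Si](C)(C)OC1=CC[C@@H](C(=O)N2[C@H](Cc3ccccc3)COC2=O)CC1
F5 | step 3 | (4S)-4-{[(4R)-4-benzyl-2-oxo-1,3-oxazolidin-3-yl]carbonyl}cyclohex-1-en-1-yl trifluoromethanesulfonate | O=S(=O)(OC1=CC[C@@H](C(=O)N2[C@H](Cc3ccccc3)COC2=O)CC1)C(F)(F)F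
F6 | step 3 | (4R)-4-benzyl-3-{[(1S)-4-(hydroxymethyl)cyclohex-3-en-1-yl]carbonyl}-1,3-oxazolidin-2-one | OCC1=CC[C@@H](C(=O)N2[C@H](Cc3ccccc3)COC2=O)CC1
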